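The balance I started from was that charged starting material can stand in 4 forms: itself, target, self-condensation product and spent catalyst. Spent catalyst can hold at most 6.00% of the charge, so my task was to reckon how the rest divides between the other two products.

| flask | starting material | coupling partner | second substrate | free catalyst | added ligand | temperature | time | remark |
|---|---|---|---|---|---|---|---|---|
| gamma | 0.10 M | 0.250 M (in portions, 4, over 10 h) | 0.500 M | 6.0 mM | 4.5 mM | 35 °C | 25 h | first portion at the start, last at 10 h |
| alpha | 0.10 M (fed, over 10 h) | 0.250 M | 0.500 M | 6.0 mM | 4.5 mM |  | 25 h | the addition at −5 °C, then warmed to 35 °C; the feed brings no volume worth counting |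
| zeta | 0.10 M (fed, over 10 h) | 0.250 M | 0.500 M | 6.0 mM | 4.5 mM | 35 °C | 25 h | all else is in the flask from the start; the feed brings no volume worth counting |
| beta | 0.10 M | 0.250 M | 0.500 M | 6.0 mM | 4.5 mM | 35 °C | 25 h | everything together at the start |

    starting material + coupling partner + free catalyst → free catalyst + target (k1 = 1.9 M⁻² min⁻¹, Ea1 = 43.0 kJ mol⁻¹)
    second substrate + coupling partner + free catalyst → free catalyst + second product (k2 = 0.50 M⁻² min⁻¹, Ea2 = 61.0 kJ mol⁻¹)
    2 starting material → self-condensation product (k3 = 0.026 M⁻¹ min⁻¹, Ea3 = 80.0 kJ mol⁻¹)
    starting material + free catalyst → spent catalyst (k4 = 0.023 M⁻¹ min⁻¹, Ea4 = 73.0 kJ mol⁻¹)
    free catalyst + added ligand ⇌ idle complex (K5 = 520 M⁻¹, k5 = 1.5 M⁻¹ min⁻¹, Ea5 = 47.0 kJ mol⁻¹, ΔH5 = −5.00 kJ mol⁻¹)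
    (constants at 35 °C)

- in percentages every species weighs as the starting material in it: one self-condensation product counts as two
- a doubled species enters its step squared and goes two at a time
- the constants hold at 35 °C; other temperatures follow from the activation energies and enthalpies

- the flask that comes out highest in amount of self-condensation product, in percent of the starting material charged; "all alike" if 1.5 percentage points covers them all (gamma / alpha / zeta / beta / all alike)
- amount of self-condensation product at the end, in percent of the starting material charged, gamma
- amount of self-condensation product at the end, in percent of the starting material charged, alpha
- amount of self-condensation product at the end, in percent of the starting material charged, zeta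
- amount of self-condensation product at the end, in percent of the starting material charged, beta

I drew beta first. I set step 5 at balance, which leaves 3.19 mM of free catalyst, and I held that and the charged [coupling partner] fixed. Step 1 is then pseudo-first-order in starting material, with constant 0.0910 h⁻¹ and half-life 7.62 h, while step 3 alone has a first half-life of 3.21 h. At the start of beta the ratio stood at 3.43; this is the split, the rate at which step 3 uses starting material over the rate at which step 1 uses it. It is twice the constant of step 3 times [starting material], over the constant of step 1 times [coupling partner][free catalyst].

The split falls in step with [starting material]. The curve of self-condensation product therefore rises steeply at first, with a knee where the split crosses one, at 0.0292 M. Below that the first-order tail takes over. The momentary share of step 3 is the split over one plus the split. Summing it from the charge down to nothing joins both ends and gives a level of one minus the logarithm of (one plus the split) over the split. For beta that is 56.6%.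

In gamma the gap between portions, 3.33 h, is about the first half-life of step 3. I therefore let the starting material see half of the partner, which makes the split 6.86 and the level 69.9%.

In zeta the feed 0.0100 M h⁻¹ meets both uses at a standing 0.0439 M, reached in about 4.39 h, less than the feed time. The split there is 1.51, and I took its share for the whole charge, 60.1%.

In alpha I assumed that the cold feed simulated the starting material and that the warmed flask ran as beta, 56.6%. The activation energy of step 3 stands above that of step 1, so whatever reacted in the cold went at a lower split, and I expected alpha below that figure. My ranking was gamma.

The forecast also named gamma, with 71% (65% to 76%), alpha 54% (48% to 60%), zeta 61% (54% to 67%) and beta 58% (52% to 64%); of gamma it wrote “partner starved early, so coupling is slower”. Its gamma stood above mine, and it put alpha below beta, where my two figures were level.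

The flasks gave 73.8% for gamma, 55.2% for alpha, 60.1% for zeta and 59.7% for beta, so gamma stood highest. Gamma's split read 1.2 at 12.3 h. Gamma's neighbour with 0.040 M of starting material has, on the same count, a split of 2.74 and a level of 51.9%; it gave 53.6%. Gamma had not come to rest: 6.73% of its starting material stood at 25.0 h, at a split of 0.783. That remainder adds 1.8 percentage points, making 75.6%. Ten times the time gave 76.0%, with coupling partner down from 55.5% to 2.58% of its charge.

All constants belong to no real substance; what happens was integrated by code.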